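(The constants used here stand for no real mixture; the rest is arithmetic.)

I charged 10 mM of starting material with 0.200 mM of protic impurity; starting material, target and isomer of the product exchange reversibly, while the impurity turns starting material into quenched substrate, a step with no way back.

starting material 10 mM; protic impurity 0.200 mM; time 2.5 h

    isomer of the product ⇌ starting material (k1 = 0.216 s⁻¹)
    starting material + protic impurity → quenched substrate (k2 = 14.6 M⁻¹ s⁻¹)
    target ⇌ isomer of the product (K3 = 1.5, k3 = 0.0656 s⁻¹)
    starting material ⇌ target (K4 = 0.68, k4 = 0.0105 s⁻¹)

1. share of the starting material used up at 2.5 h
2. target at 2.5 h, in percent of the starting material charged
3. isomer of the product at 2.5 h, in percent of the starting material charged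

I reckoned the loss to the impurity in two ways. Counting half-lives, starting material has a half-life of 0.066 h against the impurity, with the impurity held at its charge as if it never ran down. The 2.5 h hold 37.9 of these, which on that count leaves hardly any starting material. Counting amounts, one impurity takes one starting material, so the charge allows a loss of 2.00%. The two ways parted, and the first cheated, because the impurity, the limiting reagent, is the smaller charge and runs down as it reacts, one for one.

The exchange came next. Its slowest relaxation, between starting material and target by their own step alone, has a half-life of 0.445 min, and 2.5 h hold 337 of them, so I took the flask to be at rest. I carried one quantity: the rest share f, the fraction of starting material, target and isomer of the product taken together that stands as target at rest, 0.252. Applied to what the impurity leaves, f gave target 24.7%, isomer of the product 37.0% and conversion 63.7%.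

The forecast gave 63.7% conversion, 24.7% target and 37% isomer of the product, on the ground that “2.5 h is long compared with the isomerisation timescales”.

At 2.50 h the flask gave 63.7% conversion, 24.7% target and 37.0% isomer of the product, with quenched substrate at 2.00% of the starting material charged and protic impurity at 0% of its own charge. The share f of 0.252, applied to the 98.0% of the starting material that the impurity spared, returns this flask's target. The neighbour flask held 6.0 mM of starting material, so the same impurity stood at 0.0333 equiv. There f reckons target at 24.4%. That neighbour flask gave 24.3% target at 2.50 h, with quenched substrate at 3.33% of its charged starting material.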